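**Plan**

- Numbering (spiro[4.5]decane): C1 = CHOH, C2 = CH bearing the triene, C5 = spiro carbon, C6 = C(CH3)OH, C9 = alkylidene carbon, C10 = CH bearing hydroxypropyl; ring A = C1–C5, ring B = C5–C10.
- Enabling feature: O–C1–C5–C6(–O) is a 1,3-dioxygenated array with the C1 oxygen and C6 cis on ring A, which is an opened isoxazoline fused across C5–C1 at the spiro carbon.
- Retrosynthetic cuts, in order: the triene C=C next to C2 (ester aldol condensation with a ten-carbon dienal) and the C9=C bond of the enal (isopropenyl addition, oxidative transposition); C6–CH3; C5–C6 together with C1–O (nitrile oxide cycloaddition); C9–C8 (thioester–alkylzinc coupling); C10–allyl (auxiliary alkylation); C2–CH(CO2Me)2 (allylic alkylation).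
- Forward: ring A is bought as 3-ethoxycyclopentenone and fitted with both arms; ring B and the isoxazoline close together in the cycloaddition; the enal and then the triene chain are added last.
- Stereochemistry: C2 from CBS reduction, transferred by palladium with net retention; C10 from the oxazolidinone auxiliary; C5 and C1 from cycloaddition anti to the C2 arm; C6 from methyl addition anti to the C1 silyloxy group; E alkenes from Heck coupling and E1cB elimination, Z enal by thermodynamic control.

Key step: step 17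

Remark: the aldoxime is drawn as its E isomer (both isomers give the same nitrile oxide), and the carbinol of step 22 and the aldol adduct of step 27 are carried as mixtures at centres that are destroyed one step later.

**Route**

Step 1
Reactants: 1 3-ethoxycyclopent-2-en-1-one; 2 tert-butyl acetate
Product: 5 tert-butyl 2-(3-oxocyclopent-1-en-1-yl)acetate, via lithium enolate 3 (not isolated), via tertiary carbinol adduct 4 (not isolated)
Conditions: LiN(i-Pr)2, THF, −78 °C; then 1, −78 → 0 °C; then 1 M HCl, 0 °C
Reagents that add atoms: water, O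
Why: In this Stork–Danheiser sequence the ester enolate adds to the carbonyl of the vinylogous ester and acid hydrolysis of the enol ether with loss of the tertiary hydroxyl transposes the enone, which places the acetate arm on the future C5 without creating a stereocentre.

Step 2
Reactants: 5 tert-butyl 2-(3-oxocyclopent-1-en-1-yl)acetate
Product: 6 tert-butyl 2-[(3R)-3-hydroxycyclopent-1-en-1-yl]acetate
Conditions: (S)-2-methyl-CBS-oxazaborolidine (20 mol%), catecholborane, toluene, −78 °C
Reagents that add atoms: none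
Why: In this Corey–Bakshi–Shibata reduction the (S)-oxazaborolidine binds the enone with the alkene side as the large group and delivers hydride 1,2 to give the (R)-allylic alcohol, the source of the C2 configuration; any minor enantiomer becomes a separable diastereomer once the auxiliary is attached.

Step 3
Reactants: 6 tert-butyl 2-[(3R)-3-hydroxycyclopent-1-en-1-yl]acetate
Product: 7 tert-butyl 2-[(3R)-3-(acetyloxy)cyclopent-1-en-1-yl]acetate
Conditions: Ac2O, Et3N, DMAP (cat.), CH2Cl2, 0 °C
Reagents that add atoms: acetic anhydride, CC(=O)OC(C)=O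
Why: DMAP-catalysed acetylation turns the hydroxyl into a leaving group for palladium without touching the stereocentre.

Step 4
Reactants: 7 tert-butyl 2-[(3R)-3-(acetyloxy)cyclopent-1-en-1-yl]acetate; 8 dimethyl malonate
Product: 10 dimethyl 2-[(1R)-3-(2-tert-butoxy-2-oxoethyl)cyclopent-2-en-1-yl]propanedioate, via sodium malonate 9 (not isolated)
Conditions: NaH, THF, 0 °C (8 to 9); then 7, Pd(PPh3)4 (3 mol%), THF, rt
Reagents that add atoms: none
Why: In this Tsuji–Trost allylic alkylation zerovalent palladium ionises the acetate with inversion and the soft malonate attacks the unsubstituted allyl terminus anti to the metal, so the C–C bond replaces the C–O bond with net retention, the alkene stays between C5 and C1, and the cyclic allyl unit cannot racemise by syn–anti exchange.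

Step 5
Reactants: 10 dimethyl 2-[(1R)-3-(2-tert-butoxy-2-oxoethyl)cyclopent-2-en-1-yl]propanedioate
Product: 11 methyl 2-[(1S)-3-(2-tert-butoxy-2-oxoethyl)cyclopent-2-en-1-yl]acetate
Conditions: NaCl, H2O, DMSO, 150 °C
Reagents that add atoms: none
Why: In this Krapcho dealkoxycarbonylation chloride demethylates one malonate ester and the carboxylate loses CO2, while the tert-butyl ester (no SN2 dealkylation possible) and the stereocentre are untouched.

Step 6
Reactants: 11 methyl 2-[(1S)-3-(2-tert-butoxy-2-oxoethyl)cyclopent-2-en-1-yl]acetate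
Product: 13 2-[(3S)-3-(2-methoxy-2-oxoethyl)cyclopent-1-en-1-yl]acetic acid, via trimethylsilyl ester 12 (not isolated)
Conditions: Me3SiOTf, 2,6-lutidine, CH2Cl2, 0 °C; then H2O
Reagents that add atoms: none
Why: Silyl triflate-mediated tert-butyl ester cleavage expels isobutene to leave a silyl ester that water hydrolyses, a non-protic method chosen so that the trisubstituted alkene is neither protonated nor shifted and the methyl ester survives.

Step 7
Reactants: 13 2-[(3S)-3-(2-methoxy-2-oxoethyl)cyclopent-1-en-1-yl]acetic acid; 14 (4S)-4-benzyl-1,3-oxazolidin-2-one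
Product: 16 N-acyl oxazolidinone (imide) of acid 13, via mixed pivalic anhydride 15 (not isolated)
Conditions: t-BuCOCl, Et3N, THF, −20 °C; then 14, LiCl, −20 °C → rt
Reagents that add atoms: none
Why: Mixed-anhydride N-acylation under the mild LiCl/Et3N protocol attaches the Evans auxiliary at the unhindered carbonyl of the pivalic anhydride without enolising the β,γ-unsaturated acyl group.

Step 8
Reactants: 16 N-acyl oxazolidinone (imide) of acid 13; 17 allyl bromide
Product: 19 (2S)-α-allyl imide, via sodium enolate 18 (not isolated)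
Conditions: NaN(SiMe3)2, THF, −78 °C; then 17, −78 → −45 °C; pH 7 buffer at −78 °C
Reagents that add atoms: none
Why: In this Evans asymmetric alkylation the chelated (Z)-enolate forms only at the imide, whose α-hydrogens are also allylic, and is allylated at the α-carbon on the face opposite the benzyl group, which sets C10 as (S) while the much less acidic ester arm is not deprotonated.

Step 9
Reactants: 19 (2S)-α-allyl imide
Product: 20 S-ethyl thioester, methyl 2-[(1S)-3-[(2S)-1-(ethylsulfanyl)-1-oxopent-4-en-2-yl]cyclopent-2-en-1-yl]acetate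
Conditions: EtSH, n-BuLi, THF, 0 °C; then 19, 0 °C
Reagents that add atoms: ethanethiol, CCS
Why: Thiolate transacylation of the N-acyl oxazolidinone takes place at the exocyclic carbonyl with a soft, weakly basic nucleophile, which releases the auxiliary for recovery and leaves the enolisable C10 centre, the methyl ester and both alkenes alone.

Step 10
Reactants: 20 S-ethyl thioester; 21 3-bromopropyl acetate
Product: 23 methyl 2-[(1S)-3-[(4S)-8-(acetyloxy)-5-oxooct-1-en-4-yl]cyclopent-2-en-1-yl]acetate, via alkylzinc bromide 22 (not isolated)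
Conditions: 21, Zn dust, I2 (5 mol%), DMA, 70 °C; then 20, PdCl2(PPh3)2 (5 mol%), toluene, rt
Reagents that add atoms: none
Why: In this Fukuyama coupling the acyl–palladium species from oxidative addition into the C–S bond is alkylated by the functionalised alkylzinc reagent under neutral conditions, which gives the C9 ketone without over-addition, without reaction at either ester and with the least risk to the doubly activated C10 centre.

Step 11
Reactants: 23 methyl 2-[(1S)-3-[(4S)-8-(acetyloxy)-5-oxooct-1-en-4-yl]cyclopent-2-en-1-yl]acetate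
Product: 24 C9 ethylene ketal of 23
Conditions: (Me3SiOCH2)2, Me3SiOTf (5 mol%), CH2Cl2, −78 → −20 °C; pyridine quench
Reagents that add atoms: 1,2-bis(trimethylsilyloxy)ethane, C[Si](C)(C)OCCO[Si](C)(C)C
Why: Noyori ketalisation with the bis-silyl ether of glycol and catalytic silyl triflate at low temperature masks the C9 ketone without moving the β,γ-double bond or epimerising C10, and removes the acidity of the C10 hydrogen for the rest of the route.

Step 12
Reactants: 24 C9 ethylene ketal of 23
Product: 26 primary alcohol at the C10 side chain, via B-alkyl-9-BBN adduct 25 (not isolated)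
Conditions: 9-BBN, THF, 0 °C → rt; then 30% H2O2, aq. NaOAc, 0 °C → rt
Reagents that add atoms: hydrogen peroxide, OO
Why: In this hydroboration–oxidation 9-BBN adds anti-Markovnikov to the monosubstituted alkene far faster than to the trisubstituted ring alkene, and acetate-buffered peroxide oxidation spares both esters.

Step 13
Reactants: 26 primary alcohol at the C10 side chain
Product: 27 tert-butyldimethylsilyl ether of 26
Conditions: t-BuMe2SiCl, imidazole, DMF, rt
Reagents that add atoms: tert-butyldimethylsilyl chloride, CC(C)(C)[Si](C)(C)Cl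
Why: Imidazole-promoted silylation of the primary alcohol protects the future hydroxypropyl terminus for the rest of the synthesis.

Step 14
Reactants: 27 tert-butyldimethylsilyl ether of 26
Product: 28 primary alcohol at C6
Conditions: K2CO3 (cat.), MeOH, 0 °C → rt
Reagents that add atoms: none
Why: Carbonate-catalysed methanolysis (transesterification) removes the acetate while the methyl ester is degenerate and the silyl ether and ketal are stable; the C6 terminus was carried as an acetate because an aldehyde acetal could not be opened later beside the C9 ketal.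

Step 15
Reactants: 28 primary alcohol at C6
Product: 29 C6 aldehyde
Conditions: Dess–Martin periodinane, pyridine, CH2Cl2, 0 °C → rt
Reagents that add atoms: none
Why: Dess–Martin oxidation converts the primary alcohol into the aldehyde under buffered non-aqueous conditions that leave the ketal, silyl ether and alkene untouched.

Step 16
Reactants: 29 C6 aldehyde
Product: 30 cyclopentenyl aldoxime
Conditions: NH2OH·HCl, pyridine, EtOH, rt
Reagents that add atoms: hydroxylamine hydrochloride, NO.Cl
Why: Oxime condensation is selective for the aldehyde, the only other carbonyl groups being an ester and a ketal, and the E/Z composition of the oxime does not matter for the next step.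

Step 17
Reactants: 30 cyclopentenyl aldoxime
Product: 33 spiro-fused isoxazoline (1S,2S,5R,10S), via hydroximoyl chloride 31 (not isolated), via nitrile oxide 32 (not isolated)
Conditions: aq. NaOCl, CH2Cl2, 0 °C → rt, 0.01 M (slow addition of 30)
Reagents that add atoms: none
Why: Hypochlorite chlorinates the aldoxime and the hydroximoyl chloride 31 loses HCl to the nitrile oxide 32, which adds across C5=C1 in a concerted suprafacial (3+2) cycloaddition, the intramolecular nitrile oxide–alkene cycloaddition known for tethered cycloalkenes, including cases that create a quaternary carbon at the tethered alkene terminus. Ring B closes in a 6-exo sense because the tether C7–C10 lets the dipole carbon C6 reach only C5, and the isoxazoline ring is made by the cycloaddition itself through the C6–C5 and O–C1 bonds, cis-fused to ring A. The new centres C5 (spiro) and C1 are formed together and are therefore cis; their absolute sense is set by the allylic C2 arm next to the oxygen-accepting carbon, which sends the dipole to the opposite face, and the C10 centre is matched because its side chain then lies on the open C1–H side of the forming ring. The step needs the right alkene face (secured by C2), a single regiochemistry (secured by the tether) and ring closure faster than furoxan formation (secured by slow generation of the dipole at high dilution). Ketal, silyl ether and ester are inert to hypochlorite, and a 1-alkylcyclopentene is a good dipolarophile.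

Step 18
Reactants: 33 spiro-fused isoxazoline (1S,2S,5R,10S)
Product: 35 β-hydroxy ketone (C1 hydroxyl and C6 ketone), via hydroxy imine 34 (not isolated)
Conditions: Mo(CO)6, MeCN/H2O (15:1), 80 °C
Reagents that add atoms: water, O
Why: Reductive N–O cleavage with Mo(CO)6 in wet acetonitrile gives the β-hydroxy imine, which hydrolyses in situ to the β-hydroxy ketone under neutral conditions that do not trigger retro-aldol opening and keep the C1 oxygen cis to C6.

Step 19
Reactants: 35 β-hydroxy ketone (C1 hydroxyl and C6 ketone)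
Product: 36 C1 tert-butyldimethylsilyl ether of 35
Conditions: t-BuMe2SiOTf, 2,6-lutidine, CH2Cl2, −78 → 0 °C
Reagents that add atoms: tert-butyldimethylsilyl trifluoromethanesulfonate, CC(C)(C)[Si](C)(C)OS(=O)(=O)C(F)(F)F
Why: Silyl triflate silylation with a hindered pyridine base caps the neopentyl C1 hydroxyl without forming the alkoxide, so retro-aldol cleavage is avoided and a bulky group is placed on the C1 side of the ketone.

Step 20
Reactants: 36 C1 tert-butyldimethylsilyl ether of 35
Product: 37 C6 tertiary alcohol (6S)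
Conditions: MeLi, CeCl3, THF, −78 °C
Reagents that add atoms: methyllithium, [Li]C
Why: In this organocerium 1,2-addition the weakly basic methylcerium reagent adds to the hindered, enolisable C6 ketone faster than to the methyl ester and enters from the ring-B face on the C4 side, anti to the C1 silyloxy group and the C10 side chain, so the new hydroxyl is cis to C1 as required.

Step 21
Reactants: 37 C6 tertiary alcohol (6S)
Product: 38 C9 ketone
Conditions: I2 (10 mol%), acetone/H2O (50:1), rt
Reagents that add atoms: water, O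
Why: Iodine-catalysed ketal exchange in wet acetone unmasks the C9 ketone under essentially neutral conditions that the silyl ethers and the tertiary alcohol tolerate and under which enolisation toward C10 is slow.

Step 22
Reactants: 38 C9 ketone
Product: 39 C9 isopropenyl carbinol (mixture of C9 epimers)
Conditions: CH2=C(CH3)MgBr, CeCl3, THF, −78 → −40 °C
Reagents that add atoms: isopropenylmagnesium bromide, CC(=C)[Mg]Br
Why: Organocerium 1,2-addition of the isopropenyl group to the hindered C9 ketone avoids enolisation at C10 and attack on the ester, and the configuration of the new carbinol centre is unimportant because it is destroyed in the next step.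

Step 23
Reactants: 39 C9 isopropenyl carbinol (mixture of C9 epimers)
Product: 42 (Z)-tetrasubstituted enal, via tertiary chromate ester 40 (not isolated), via primary allylic chromate ester 41 (not isolated)
Conditions: [C5H5NH][CrO3Cl] (pyridinium chlorochromate), 4 Å MS, CH2Cl2, rt
Reagents that add atoms: pyridinium chlorochromate, [O-][Cr](=O)(=O)Cl.c1cc[nH+]cc1
Why: In this Babler–Dauben oxidative transposition the tertiary allylic chromate ester of either C9 epimer undergoes a [3,3] shift and the resulting primary chromate is oxidised to the enal; the Z isomer, with the flat formyl group and not the methyl group beside the branched C10, should be the more stable one, and the isomers can be equilibrated (catalytic I2, light) and separated at this triene-free stage.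

Step 24
Reactants: 42 (Z)-tetrasubstituted enal
Product: 43 dioxolane acetal of enal 42
Conditions: (Me3SiOCH2)2, Me3SiOTf (5 mol%), CH2Cl2, −78 → −40 °C; pyridine quench
Reagents that add atoms: 1,2-bis(trimethylsilyloxy)ethane, C[Si](C)(C)OCCO[Si](C)(C)C
Why: Noyori acetalisation masks the aldehyde at low temperature so that the ester arm can be treated with strong base and hydride; the tetrasubstituted alkene does not migrate, and a trimethylsilyl ether that might form at the hindered C6 hydroxyl would be lost on work-up or in the last step.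

Step 25
Reactants: 44 6-methylhept-5-en-2-one
Product: 46 6-methylhepta-1,5-dien-2-yl trifluoromethanesulfonate, via lithium enolate 45 (not isolated)
Conditions: LiN(i-Pr)2, THF, −78 °C; then PhNTf2, −78 → 0 °C
Reagents that add atoms: N-phenylbis(trifluoromethanesulfonimide), O=S(=O)(N(c1ccccc1)S(=O)(=O)C(F)(F)F)C(F)(F)F
Why: Kinetic deprotonation of the methyl ketone at the methyl group and O-triflation of the enolate give the terminal enol triflate regioselectively.

Step 26
Reactants: 46 6-methylhepta-1,5-dien-2-yl trifluoromethanesulfonate; 47 acrolein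
Product: 48 (2E)-8-methyl-4-methylidenenona-2,7-dienal
Conditions: Pd(OAc)2 (5 mol%), PPh3 (10 mol%), Et3N, DMF, 50 °C
Reagents that add atoms: none
Why: Heck coupling of the enol triflate with acrolein forms the (E)-dienal through syn-insertion and syn-β-hydride elimination, the trisubstituted alkene being inert.

Step 27
Reactants: 43 dioxolane acetal of enal 42; 48 (2E)-8-methyl-4-methylidenenona-2,7-dienal
Product: 50 β-hydroxy ester (aldol adduct; mixture at the two new centres), via lithium ester enolate 49 (not isolated)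
Conditions: LiN(i-Pr)2 (2.3 equiv), THF, −78 °C; then 48, −78 °C
Reagents that add atoms: none
Why: In this aldol addition the lithium enolate of the methyl ester (one further equivalent of base is taken up by the C6 hydroxyl) adds 1,2 to the non-enolisable dienal, and the mixture at the two new centres is erased in the next step.

Step 28
Reactants: 50 β-hydroxy ester (aldol adduct; mixture at the two new centres)
Product: 52 (2E,4E)-trienoate, via acetate 51 (not isolated)
Conditions: Ac2O, DMAP, Et3N, CH2Cl2, 0 °C → rt; then DBU, rt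
Reagents that add atoms: none
Why: Acetylation of the secondary aldol hydroxyl (the tertiary alcohol does not react) and E1cB elimination with DBU give the conjugated ester with the thermodynamically preferred E geometry, in which the dienyl chain is trans to the ester and cis to the ring.

Step 29
Reactants: 52 (2E,4E)-trienoate
Product: 53 trienyl allylic alcohol
Conditions: i-Bu2AlH, CH2Cl2, −78 → −40 °C; aq. potassium sodium tartrate
Reagents that add atoms: none
Why: Hydride reduction with i-Bu2AlH takes the conjugated ester 1,2 to the allylic alcohol at low temperature without touching the dioxolane, the silyl ethers or the triene.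

Step 30
Reactants: 53 trienyl allylic alcohol
Product: 55 CNP0246965.1, via desilylated acetal 54 (not isolated)
Conditions: HF·pyridine, pyridine, THF, 0 °C → rt; then aq. oxalic acid, rt
Reagents that add atoms: water, O
Why: Fluoride-mediated desilylation with buffered HF·pyridine removes both silyl ethers and mild aqueous acid then hydrolyses the allylic dioxolane, whose oxocarbenium ion forms easily, releasing the enal without disturbing the triene or the five stereocentres.

**Compound list** (TBS = tert-butyldimethylsilyl; spiro numbering as in the plan)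

1 | 3-ethoxycyclopent-2-en-1-one | CCOC1=CC(=O)CC1 | starting material
2 | tert-butyl acetate | CC(=O)OC(C)(C)C | starting material
3 | lithium 1-tert-butoxyethen-1-olate (enolate of 2) | [Li+].[O-]C(=C)OC(C)(C)C | intermediate (not isolated)
4 | tert-butyl 2-(3-ethoxy-1-hydroxycyclopent-2-en-1-yl)acetate (racemic; lithium alkoxide in the flask) | CCOC1=CC(O)(CC(=O)OC(C)(C)C)CC1 | intermediate (not isolated)
5 | tert-butyl 2-(3-oxocyclopent-1-en-1-yl)acetate | CC(C)(C)OC(=O)CC1=CC(=O)CC1 | intermediate
6 | tert-butyl 2-[(3R)-3-hydroxycyclopent-1-en-1-yl]acetate | CC(C)(C)OC(=O)CC1=C[C@H](O)CC1 | intermediate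
7 | tert-butyl 2-[(3R)-3-(acetyloxy)cyclopent-1-en-1-yl]acetate | CC(C)(C)OC(=O)CC1=C[C@H](OC(C)=O)CC1 | intermediate
8 | dimethyl malonate | COC(=O)CC(=O)OC | starting material
9 | sodium dimethyl malonate | [Na+].COC(=O)[CH-]C(=O)OC | intermediate (not isolated)
10 | dimethyl 2-[(1R)-3-(2-tert-butoxy-2-oxoethyl)cyclopent-2-en-1-yl]propanedioate (R by CIP priority; same spatial arrangement as 11) | CC(C)(C)OC(=O)CC1=C[C@H](C(C(=O)OC)C(=O)OC)CC1 | intermediate
11 | methyl 2-[(1S)-3-(2-tert-butoxy-2-oxoethyl)cyclopent-2-en-1-yl]acetate | CC(C)(C)OC(=O)CC1=C[C@H](CC(=O)OC)CC1 | intermediate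
12 | trimethylsilyl 2-[(3S)-3-(2-methoxy-2-oxoethyl)cyclopent-1-en-1-yl]acetate | C[Si](C)(C)OC(=O)CC1=C[C@H](CC(=O)OC)CC1 | intermediate (not isolated)
13 | 2-[(3S)-3-(2-methoxy-2-oxoethyl)cyclopent-1-en-1-yl]acetic acid | OC(=O)CC1=C[C@H](CC(=O)OC)CC1 | intermediate
14 | (4S)-4-benzyl-1,3-oxazolidin-2-one | O=C1N[C@@H](Cc2ccccc2)CO1 | starting material
15 | mixed anhydride of 13 with 2,2-dimethylpropanoic acid | CC(C)(C)C(=O)OC(=O)CC1=C[C@H](CC(=O)OC)CC1 | intermediate (not isolated)
16 | methyl 2-[(1S)-3-{2-[(4S)-4-benzyl-2-oxo-1,3-oxazolidin-3-yl]-2-oxoethyl}cyclopent-2-en-1-yl]acetate | O=C1OC[C@H](Cc2ccccc2)N1C(=O)CC3=C[C@H](CC(=O)OC)CC3 | intermediate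
17 | allyl bromide | C=CCBr | starting material
18 | sodium (Z)-enolate of imide 16 | [Na+].[O-]/C(N1[C@@H](Cc2ccccc2)COC1=O)=C\C3=C[C@H](CC(=O)OC)CC3 | intermediate (not isolated)
19 | methyl 2-[(1S)-3-{(2S)-1-[(4S)-4-benzyl-2-oxo-1,3-oxazolidin-3-yl]-1-oxopent-4-en-2-yl}cyclopent-2-en-1-yl]acetate | O=C1OC[C@H](Cc2ccccc2)N1C(=O)[C@@H](CC=C)C3=C[C@H](CC(=O)OC)CC3 | intermediate
20 | methyl 2-[(1S)-3-[(2S)-1-(ethylsulfanyl)-1-oxopent-4-en-2-yl]cyclopent-2-en-1-yl]acetate | CCSC(=O)[C@@H](CC=C)C1=C[C@H](CC(=O)OC)CC1 | intermediate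
21 | 3-bromopropyl acetate | CC(=O)OCCCBr | starting material
22 | [3-(acetyloxy)propyl]zinc bromide | CC(=O)OCCC[Zn]Br | intermediate (not isolated)
23 | methyl 2-[(1S)-3-[(4S)-8-(acetyloxy)-5-oxooct-1-en-4-yl]cyclopent-2-en-1-yl]acetate | CC(=O)OCCCC(=O)[C@@H](CC=C)C1=C[C@H](CC(=O)OC)CC1 | intermediate
24 | methyl 2-[(1S)-3-[(1S)-1-{2-[3-(acetyloxy)propyl]-1,3-dioxolan-2-yl}but-3-en-1-yl]cyclopent-2-en-1-yl]acetate | CC(=O)OCCCC1(OCCO1)[C@@H](CC=C)C2=C[C@H](CC(=O)OC)CC2 | intermediate
25 | B-alkyl-9-borabicyclo[3.3.1]nonane adduct of 24 (boron on the terminal carbon) | CC(=O)OCCCC1(OCCO1)[C@@H](CCCB3C4CCCC3CCC4)C2=C[C@H](CC(=O)OC)CC2 | intermediate (not isolated)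
26 | methyl 2-[(1S)-3-[(1S)-1-{2-[3-(acetyloxy)propyl]-1,3-dioxolan-2-yl}-4-hydroxybutyl]cyclopent-2-en-1-yl]acetate | CC(=O)OCCCC1(OCCO1)[C@@H](CCCO)C2=C[C@H](CC(=O)OC)CC2 | intermediate
27 | methyl 2-[(1S)-3-[(1S)-1-{2-[3-(acetyloxy)propyl]-1,3-dioxolan-2-yl}-4-(TBS-oxy)butyl]cyclopent-2-en-1-yl]acetate | CC(=O)OCCCC1(OCCO1)[C@@H](CCCO[Si](C)(C)C(C)(C)C)C2=C[C@H](CC(=O)OC)CC2 | intermediate
28 | methyl 2-[(1S)-3-[(1S)-4-(TBS-oxy)-1-[2-(3-hydroxypropyl)-1,3-dioxolan-2-yl]butyl]cyclopent-2-en-1-yl]acetate | OCCCC1(OCCO1)[C@@H](CCCO[Si](C)(C)C(C)(C)C)C2=C[C@H](CC(=O)OC)CC2 | intermediate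
29 | methyl 2-[(1S)-3-[(1S)-4-(TBS-oxy)-1-[2-(3-oxopropyl)-1,3-dioxolan-2-yl]butyl]cyclopent-2-en-1-yl]acetate | O=CCCC1(OCCO1)[C@@H](CCCO[Si](C)(C)C(C)(C)C)C2=C[C@H](CC(=O)OC)CC2 | intermediate
30 | methyl 2-[(1S)-3-[(1S)-4-(TBS-oxy)-1-{2-[(3E)-3-(hydroxyimino)propyl]-1,3-dioxolan-2-yl}butyl]cyclopent-2-en-1-yl]acetate | O/N=C/CCC1(OCCO1)[C@@H](CCCO[Si](C)(C)C(C)(C)C)C2=C[C@H](CC(=O)OC)CC2 | intermediate (key-step precursor)
31 | hydroximoyl chloride of 30 (C6 bears Cl; C=N geometry not defined) | ON=C(Cl)CCC1(OCCO1)[C@@H](CCCO[Si](C)(C)C(C)(C)C)C2=C[C@H](CC(=O)OC)CC2 | intermediate (not isolated)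
32 | nitrile oxide of 30 (C6≡N–O) | [O-][N+]#CCCC1(OCCO1)[C@@H](CCCO[Si](C)(C)C(C)(C)C)C2=C[C@H](CC(=O)OC)CC2 | intermediate (not isolated)
33 | methyl [(1S,2S,5R,10S)-10-[3-(TBS-oxy)propyl]-9,9-(ethylenedioxy)spiro[4.5]decan-2-yl]acetate with an O–N=C6 isoxazoline fused across C1–C5 | COC(=O)C[C@@H]1CC[C@]2([C@H](CCCO[Si](C)(C)C(C)(C)C)C3(OCCO3)CCC2=NO4)[C@H]14 | intermediate (key-step product)
34 | methyl [(1S,2S,5R,10S)-10-[3-(TBS-oxy)propyl]-9,9-(ethylenedioxy)-1-hydroxy-6-iminospiro[4.5]decan-2-yl]acetate | COC(=O)C[C@@H]1CC[C@]2([C@H](CCCO[Si](C)(C)C(C)(C)C)C3(OCCO3)CCC2=N)[C@H]1O | intermediate (not isolated)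
35 | methyl [(1S,2S,5S,10S)-10-[3-(TBS-oxy)propyl]-9,9-(ethylenedioxy)-1-hydroxy-6-oxospiro[4.5]decan-2-yl]acetate | COC(=O)C[C@@H]1CC[C@]2([C@H](CCCO[Si](C)(C)C(C)(C)C)C3(OCCO3)CCC2=O)[C@H]1O | intermediate
36 | methyl [(1S,2S,5S,10S)-1-(TBS-oxy)-10-[3-(TBS-oxy)propyl]-9,9-(ethylenedioxy)-6-oxospiro[4.5]decan-2-yl]acetate | COC(=O)C[C@@H]1CC[C@]2([C@H](CCCO[Si](C)(C)C(C)(C)C)C3(OCCO3)CCC2=O)[C@H]1O[Si](C)(C)C(C)(C)C | intermediate
37 | methyl [(1S,2S,5S,6S,10S)-1-(TBS-oxy)-10-[3-(TBS-oxy)propyl]-9,9-(ethylenedioxy)-6-hydroxy-6-methylspiro[4.5]decan-2-yl]acetate | COC(=O)C[C@@H]1CC[C@]2([C@H](CCCO[Si](C)(C)C(C)(C)C)C3(OCCO3)CC[C@]2(C)O)[C@H]1O[Si](C)(C)C(C)(C)C | intermediate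
38 | methyl [(1S,2S,5S,6S,10S)-1-(TBS-oxy)-10-[3-(TBS-oxy)propyl]-6-hydroxy-6-methyl-9-oxospiro[4.5]decan-2-yl]acetate | COC(=O)C[C@@H]1CC[C@]2([C@H](CCCO[Si](C)(C)C(C)(C)C)C(=O)CC[C@]2(C)O)[C@H]1O[Si](C)(C)C(C)(C)C | intermediate
39 | methyl [(1S,2S,5S,6S,10S)-1-(TBS-oxy)-10-[3-(TBS-oxy)propyl]-6,9-dihydroxy-6-methyl-9-(prop-1-en-2-yl)spiro[4.5]decan-2-yl]acetate (C9 epimers) | COC(=O)C[C@@H]1CC[C@]2([C@H](CCCO[Si](C)(C)C(C)(C)C)C(O)(C(C)=C)CC[C@]2(C)O)[C@H]1O[Si](C)(C)C(C)(C)C | intermediate
40 | C9 hydrogen chromate ester of 39 | COC(=O)C[C@@H]1CC[C@]2([C@H](CCCO[Si](C)(C)C(C)(C)C)C(O[Cr](=O)(=O)O)(C(C)=C)CC[C@]2(C)O)[C@H]1O[Si](C)(C)C(C)(C)C | intermediate (not isolated)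
41 | transposed primary allylic hydrogen chromate ester (C9=C(CH3)CH2O–Cr) | COC(=O)C[C@@H]1CC[C@]2([C@H](CCCO[Si](C)(C)C(C)(C)C)/C(=C(/C)CO[Cr](=O)(=O)O)CC[C@]2(C)O)[C@H]1O[Si](C)(C)C(C)(C)C | intermediate (not isolated)
42 | methyl [(1S,2S,5S,6S,9Z,10R)-1-(TBS-oxy)-10-[3-(TBS-oxy)propyl]-6-hydroxy-6-methyl-9-(1-oxopropan-2-ylidene)spiro[4.5]decan-2-yl]acetate (10R only through a change of CIP priority at C9; no inversion) | COC(=O)C[C@@H]1CC[C@]2([C@H](CCCO[Si](C)(C)C(C)(C)C)/C(=C(/C)C=O)CC[C@]2(C)O)[C@H]1O[Si](C)(C)C(C)(C)C | intermediate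
43 | methyl [(1S,2S,5S,6S,9Z,10R)-1-(TBS-oxy)-10-[3-(TBS-oxy)propyl]-9-[1-(1,3-dioxolan-2-yl)ethylidene]-6-hydroxy-6-methylspiro[4.5]decan-2-yl]acetate | COC(=O)C[C@@H]1CC[C@]2([C@H](CCCO[Si](C)(C)C(C)(C)C)/C(=C(/C)C3OCCO3)CC[C@]2(C)O)[C@H]1O[Si](C)(C)C(C)(C)C | intermediate
44 | 6-methylhept-5-en-2-one | CC(=O)CCC=C(C)C | starting material
45 | lithium 6-methylhepta-1,5-dien-2-olate | [Li+].[O-]C(=C)CCC=C(C)C | intermediate (not isolated)
46 | 6-methylhepta-1,5-dien-2-yl trifluoromethanesulfonate | C=C(OS(=O)(=O)C(F)(F)F)CCC=C(C)C | intermediate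
47 | acrolein (prop-2-enal) | C=CC=O | starting material
48 | (2E)-8-methyl-4-methylidenenona-2,7-dienal | O=C/C=C/C(=C)CCC=C(C)C | intermediate
49 | dilithium salt of 43 (ester enolate and C6 alkoxide; enolate geometry not defined) | [Li+].[Li+].COC([O-])=C[C@@H]1CC[C@]2([C@H](CCCO[Si](C)(C)C(C)(C)C)/C(=C(/C)C3OCCO3)CC[C@]2(C)[O-])[C@H]1O[Si](C)(C)C(C)(C)C | intermediate (not isolated)
50 | methyl (4E)-3-hydroxy-10-methyl-6-methylidene-2-[spirocycle of 43 attached at C2]undeca-4,9-dienoate (mixture at C2 and C3 of the chain) | COC(=O)C(C(O)/C=C/C(=C)CCC=C(C)C)[C@@H]1CC[C@]2([C@H](CCCO[Si](C)(C)C(C)(C)C)/C(=C(/C)C3OCCO3)CC[C@]2(C)O)[C@H]1O[Si](C)(C)C(C)(C)C | intermediate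
51 | 3-O-acetate of 50 | COC(=O)C(C(OC(C)=O)/C=C/C(=C)CCC=C(C)C)[C@@H]1CC[C@]2([C@H](CCCO[Si](C)(C)C(C)(C)C)/C(=C(/C)C3OCCO3)CC[C@]2(C)O)[C@H]1O[Si](C)(C)C(C)(C)C | intermediate (not isolated)
52 | methyl (2E,4E)-10-methyl-6-methylidene-2-[spirocycle of 43 attached at C2]undeca-2,4,9-trienoate | C=C(/C=C/C=C(/C(=O)OC)[C@@H]1CC[C@]2([C@H](CCCO[Si](C)(C)C(C)(C)C)/C(=C(/C)C3OCCO3)CC[C@]2(C)O)[C@H]1O[Si](C)(C)C(C)(C)C)CCC=C(C)C | intermediate
53 | (2E,4E)-10-methyl-6-methylidene-2-[spirocycle of 43 attached at C2]undeca-2,4,9-trien-1-ol | C=C(/C=C/C=C(/CO)[C@@H]1CC[C@]2([C@H](CCCO[Si](C)(C)C(C)(C)C)/C(=C(/C)C3OCCO3)CC[C@]2(C)O)[C@H]1O[Si](C)(C)C(C)(C)C)CCC=C(C)C | intermediate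
54 | dioxolane acetal of the target (both silyl groups removed) | C=C(/C=C/C=C(/CO)[C@@H]1CC[C@]2([C@H](CCCO)/C(=C(/C)C3OCCO3)CC[C@]2(C)O)[C@H]1O)CCC=C(C)C | intermediate (not isolated)
55 | CNP0246965.1, (2Z)-2-[(1S,2S,5S,6S,10R)-1,6-dihydroxy-2-[(2E,4E)-1-hydroxy-10-methyl-6-methylideneundeca-2,4,9-trien-2-yl]-10-(3-hydroxypropyl)-6-methylspiro[4.5]decan-9-ylidene]propanal | C=C(/C=C/C=C(/CO)[C@@H]1CC[C@]2([C@H](CCCO)/C(=C(/C)C=O)CC[C@]2(C)O)[C@H]1O)CCC=C(C)C | target

**Step count and risks**

Total step count: 30. Longest linear sequence: 28 steps (steps 1–24 and 27–30; steps 25–26 make dienal 48).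

Steps most likely to fail:

1. Step 23 (oxidative transposition to the tetrasubstituted enal). The [3,3] shift of the hindered tertiary chromate may stall or be outrun by dehydration of the tertiary allylic alcohol. The oxygen may also be delivered so that the formyl group ends up beside C8, with equilibration not favouring the Z isomer strongly enough. The fallback makes the C9=C bond by carbonyl olefination and sets out from ketone 38. Peterson reaction with the lithium aza-enolate of N-tert-butyl-2-(trimethylsilyl)propan-1-imine (LiN(i-Pr)2, THF, −78 → 0 °C) should give the β-silyl carbinol adduct F1. This loses silanolate by syn-elimination to the α,β-unsaturated N-tert-butyl aldimine F2. Hydrolysis with aqueous oxalic acid returns to the route at enal 42. No chromate or allylic cation is involved, so dehydration is avoided; the geometry is again settled by equilibration and separation at the stage of 42.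

2. Step 17 (nitrile oxide cycloaddition). Ring closure onto the trisubstituted alkene may be slower than dimerisation of the dipole to a furoxan, and facial selectivity may be incomplete. The fallback uses a silyl nitronate as the dipole and sets out from alcohol 28. Appel iodination (I2, PPh3, imidazole) gives the iodide F3, and nitrite displacement (NaNO2, phloroglucinol, DMF) gives the nitroalkane F4. Silylation (Me3SiCl, Et3N, benzene) gives the silyl nitronate F5, which does not dimerise and should add across C5=C1 through the same tether to the N-silyloxy isoxazolidine F6, forming the same C6–C5 and O–C1 bonds. Acid (TsOH, Et2O) eliminates silanol and the route is rejoined at isoxazoline 33.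

3. Step 20 (methyl addition at C6). At the temperature the hindered ketone needs, the organometallic may also attack or enolise the methyl ester. The fallback masks the ester as its carboxylate and sets out from ketone 36. Saponification (LiOH, THF/H2O) gives the keto acid F7. MeLi/CeCl3 (excess, −78 °C) on its lithium carboxylate, which is inert to the organocerium reagent, gives the hydroxy acid F8. Esterification with Me3SiCHN2 in MeOH/toluene returns to the route at tertiary alcohol 37.

**Further compounds**

F1 | step 23 | β-silyl carbinol adduct of 38 (C9 carbinol bearing C(CH3)(SiMe3)CH=N-t-Bu; new centres not defined) | COC(=O)C[C@@H]1CC[C@]2([C@H](CCCO[Si](C)(C)C(C)(C)C)C(O)(C(C)(C=NC(C)(C)C)[Si](C)(C)C)CC[C@]2(C)O)[C@H]1O[Si](C)(C)C(C)(C)C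
F2 | step 23 | N-tert-butyl aldimine of enal 42 | COC(=O)C[C@@H]1CC[C@]2([C@H](CCCO[Si](C)(C)C(C)(C)C)/C(=C(/C)C=NC(C)(C)C)CC[C@]2(C)O)[C@H]1O[Si](C)(C)C(C)(C)C
F3 | step 17 | primary iodide from alcohol 28 | ICCCC1(OCCO1)[C@@H](CCCO[Si](C)(C)C(C)(C)C)C2=C[C@H](CC(=O)OC)CC2
F4 | step 17 | primary nitroalkane (C6–NO2) | [O-][N+](=O)CCCC1(OCCO1)[C@@H](CCCO[Si](C)(C)C(C)(C)C)C2=C[C@H](CC(=O)OC)CC2
F5 | step 17 | trimethylsilyl nitronate of F4 | C[Si](C)(C)O[N+]([O-])=CCCC1(OCCO1)[C@@H](CCCO[Si](C)(C)C(C)(C)C)C2=C[C@H](CC(=O)OC)CC2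
F6 | step 17 | N-(trimethylsilyloxy)isoxazolidine corresponding to 33 (C6 is CH; its configuration not defined) | COC(=O)C[C@@H]1CC[C@]2([C@H](CCCO[Si](C)(C)C(C)(C)C)C3(OCCO3)CCC2N(O[Si](C)(C)C)O4)[C@H]14
F7 | step 20 | carboxylic acid from ester 36 | OC(=O)C[C@@H]1CC[C@]2([C@H](CCCO[Si](C)(C)C(C)(C)C)C3(OCCO3)CCC2=O)[C@H]1O[Si](C)(C)C(C)(C)C
F8 | step 20 | hydroxy acid corresponding to 37 | OC(=O)C[C@@H]1CC[C@]2([C@H](CCCO[Si](C)(C)C(C)(C)C)C3(OCCO3)CC[C@]2(C)O)[C@H]1O[Si](C)(C)C(C)(C)C
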